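The ratio c(complex with one exchanged)/c(starting complex) at the peak of a closed flask tells me which vessel to charge next.

| setting | Thursday's | Sunday's | Saturday's | elm | ash | oak | maple |
|---|---|---|---|---|---|---|---|
| starting complex | 0.30 M | 0.20 M | 0.45 M | 0.30 M (fed, over 2.00 h) | 0.30 M | 0.30 M | 0.30 M |
| incoming ligand | 0.60 M | 0.60 M | 0.60 M | 0.600 M | 0.600 M | 0.600 M | 0.600 M |
| leaving ligand | 1.5 M | 1.5 M | 1.5 M | 1.50 M | 1.50 M | 1.50 M | 1.50 M |
| remark | run made earlier | run made earlier | run made earlier | a stirred flask in which starting complex is dosed at a steady rate over 2.00 h without added volume, worked up at 2.0 h | a closed flask charged with all of it at once and left for 2.0 h | a single well-mixed tank run continuously and read at steady state, 20.0 h in it on average | one stirred flow tank at steady state, fed with the mixture as stated, mean residence time 2.0 h |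
| time |  |  |  | 2.0 h | 2.0 h |  |  |

- Thursday's (time / min: complex with one exchanged / %, starting complex / %): 8.00: 60.6, 35.8; 25.0: 74.7, 12.8; 40.0: 75.9, 7.9; 60.0: 75.7, 4.4; 90.0: 72.4, 2.7; 120: 70.2, 1.8
- Sunday's (time / min: complex with one exchanged / %, starting complex / %): 8.00: 62.0, 33.2; 12.0: 70.1, 23.4; 20.0: 74.4, 11.6; 40.0: 75.6, 4.4; 60.0: 71.3, 2.3; 90.0: 66.3, 0
- Saturday's (time / min: complex with one exchanged / %, starting complex / %): 6.00: 51.1, 47.9; 20.0: 70.1, 22.6; 30.0: 72.7, 17.6; 50.0: 74.6, 13.4; 80.0: 76.7, 10.9; 90.0: 76.2, 8.9

(scatter of a reading: 0.5 percentage points)

- the set-up with the highest amount of complex with one exchanged at the outlet or at the end, in percent of the starting complex put in ("none" if the first two lie within 2 percentage points) (elm / ash / oak / maple / none)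
- amount of complex with one exchanged at the outlet or at the end, in percent of the starting complex put in, elm
- amount of complex with one exchanged at the outlet or at the end, in percent of the starting complex put in, ash
- amount of complex with one exchanged at the outlet or at the end, in percent of the starting complex put in, oak
- amount of complex with one exchanged at the outlet or at the end, in percent of the starting complex put in, maple

- the stated concentrations are those of everything mixed, before any reaction; amounts are the same in each set-up
- the feed brings no volume worth counting
- the earlier runs were made in a closed, stirred flask

1. At the peak of a closed flask, the step from starting complex makes complex with one exchanged as fast as the next step, its further exchange, takes it. I assume each step runs in proportion to c(incoming ligand), so that concentration cancels and the peak ratio equals the ratio of the two rate constants. This is the selectivity factor, and I call it S.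
2. If S is one constant, the peak height should not move with the charge, and the highest readings are 75.9%, 75.6% and 76.7%, though the charge runs from 0.20 M to 0.45 M.
3. Thursday's reading at 40.0 min gives 9.61, the peak ratio S. It is a coarse reading, since Saturday's peak reads 7.04 and Sunday's 17.2. Equal steps, the zero of this scale, give S = 1.
4. Now take a tank at steady state, with m the share of starting complex at the outlet and u the share converted. The outlet share of complex with one exchanged is y = u·m·S/(m·S + u).
5. Over m, y peaks at 57.2%, reached at m = 24.4%; equal steps give 25.0%.
6. Ash repeats Thursday's charge and time, so I expect 70.2%, more than the tank ceiling, and more than the 64.9% that Sunday's ratio gives in the same formula. I charge ash and leave oak and maple out. I hold no number for elm. If stopping earlier is allowed, I stop near 40.0 min.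

The forecast names ash, with elm 60%, ash 70%, oak 66% and maple 60%, says of ash “this is Thursday's run at 120 min”, and puts oak above my ceiling.

The flask gives ash as best: elm 51.2%, ash 69.9%, oak 37.6%, maple 54.7%.

    starting complex + incoming ligand → leaving ligand + complex with one exchanged (k = 0.320 M⁻¹ min⁻¹)
    complex with one exchanged + incoming ligand → leaving ligand + complex with two exchanged (k = 0.0350 M⁻¹ min⁻¹)
    complex with two exchanged + incoming ligand ⇌ leaving ligand + complex with three exchanged (K = 3.80, k = 0.130 M⁻¹ min⁻¹)
    2 incoming ligand → homo dimer (k = 0.0340 M⁻¹ min⁻¹)
    incoming ligand ⇌ dormant form (K = 0.200, k = 0.0120 min⁻¹)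

Maple holds m = 17.9% at its outlet, and with S = 9.61 the tank rule gives 55.6% against the 54.7% found. Oak holds c(starting complex) = 0.0207 M, so m = 6.88%, and the same rule gives 38.7% against 37.6%.

The runs are simulated with made-up constants; the scatter is artificial.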